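**Retrosynthetic overview**
1. The succinimide ring is closed last (N–C16) from a cyano acyl-oxazolidinone; C12–C13 comes from an Evans syn-aldol on the C12 aldehyde.
2. Rings A and B are formed in one radical cascade (ring A first, then ring B): hydrogen-atom-transfer bicyclisation of an acyclic dichlorotriene makes C4–C5 and C9–C10 and releases the exocyclic C8=C17 alkene.
3. All three stereocentres that steer the cascade (C2, C3, C7) are set on the open chain: C2–Cl by organocatalytic α-chlorination, C3–C4 by Grignard addition, C3–Cl by SN2 inversion.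
4. The chain is built by cross-metathesis (C8=C9), Paterson aldol (C6–C7), Evans–Tishchenko reduction (C7 acetate) and Claisen rearrangement (C1–C3, E-C5=C10).

Assumption: 4,4-dimethoxybut-1-ene (2) is taken as a catalogue chemical; atom labels C1–C20 in the text follow labdane numbering of the target.

**Step 1**
Reactants: 1 methacrolein; 2 4,4-dimethoxybut-1-ene
Product: 3 (E)-5,5-dimethoxy-2-methylpent-2-enal
Conditions: second-generation Hoveyda–Grubbs catalyst RuCl2(H2IMes)(=CH-C6H4-2-OiPr) (3 mol %), 1 (3 equiv), CH2Cl2, 40 °C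
Reagents that add atoms: none
Why: Olefin cross-metathesis of a terminal alkene with the 1,1-disubstituted enal gives the (E)-trisubstituted enal, because the conjugated product does not re-enter metathesis and the E isomer is strongly favoured.

**Step 2**
Reactants: 3 (E)-5,5-dimethoxy-2-methylpent-2-enal; 4 3-methylbut-3-en-2-one
Product: 5 (5S,6E)-5-hydroxy-9,9-dimethoxy-2,6-dimethylnona-1,6-dien-3-one
Conditions: 4, (+)-Ipc2BCl, Et3N, Et2O, 0 °C; then 3, −78 → −20 °C; then MeOH, pH 7 buffer, 30% H2O2, 0 °C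
Reagents that add atoms: none
Why: Paterson boron aldol reaction, in which the diisopinocampheyl enol borinate of the methyl ketone adds to the Si face of the enal under reagent control and sets C7 as (S); the minor enantiomer becomes a separable diastereomer after step 6.

**Step 3**
Reactants: 5 (5S,6E)-5-hydroxy-9,9-dimethoxy-2,6-dimethylnona-1,6-dien-3-one; 6 acetaldehyde
Product: 7 (3S,5S,6E)-3-hydroxy-9,9-dimethoxy-2,6-dimethylnona-1,6-dien-5-yl acetate
Conditions: MeCHO (6 equiv), SmI2 (20 mol %), THF, −10 °C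
Reagents that add atoms: none
Why: Evans–Tishchenko reduction, in which the samarium-bound hemiacetal of acetaldehyde delivers hydride intramolecularly to the ketone, so one operation reduces the ketone (1,3-anti; this centre is destroyed in step 4) and puts the acetyl group only on the C7 oxygen.

**Step 4**
Reactants: 7 (3S,5S,6E)-3-hydroxy-9,9-dimethoxy-2,6-dimethylnona-1,6-dien-5-yl acetate; 8 ethyl vinyl ether
Product: 10 (4E,7S,8E)-11,11-dimethoxy-4,8-dimethyl-1-oxoundeca-4,8-dien-7-yl acetate, via allyl vinyl ether 9 (not isolated)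
Conditions: ethyl vinyl ether (solvent), Hg(OAc)2 (10 mol %), reflux; then PhMe, 110 °C
Reagents that add atoms: none
Why: Transvinylation followed by Claisen rearrangement through a chair transition state with the C6 chain equatorial builds C1–C3 as the aldehyde and the (E)-C5=C10 alkene, the 2-methyl group of the allyl unit enforcing high E selectivity.

**Step 5**
Reactants: 10 (4E,7S,8E)-11,11-dimethoxy-4,8-dimethyl-1-oxoundeca-4,8-dien-7-yl acetate
Product: 11 (2R,4E,7S,8E)-2-chloro-11,11-dimethoxy-4,8-dimethyl-1-oxoundeca-4,8-dien-7-yl acetate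
Conditions: NCS (1.3 equiv), (2S,5S)-2,5-diphenylpyrrolidine (10 mol %), CH2Cl2, −20 °C; pentane, filter, use crude at once
Reagents that add atoms: N-chlorosuccinimide, ClN1C(=O)CCC1=O
Why: Enamine-catalysed enantioselective α-chlorination of the aldehyde sets C2 as (R) under catalyst control, the (2S,5S) catalyst being the antipode of the one that gives (S)-2-chloroalkanals.

**Step 6**
Reactants: 11 (2R,4E,7S,8E)-2-chloro-11,11-dimethoxy-4,8-dimethyl-1-oxoundeca-4,8-dien-7-yl acetate; 12 isopropenylmagnesium bromide, CH2=C(CH3)MgBr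
Product: 13 (3S,4R,6E,9S,10E)-4-chloro-3-hydroxy-13,13-dimethoxy-2,6,10-trimethyltrideca-1,6,10-trien-9-yl acetate
Conditions: 12 (1.05 equiv), THF, −78 °C; aq NH4Cl
Reagents that add atoms: none
Why: Grignard addition to an α-chloroaldehyde follows the Cornforth–Evans model and gives the 1,2-anti chlorohydrin, and at −78 °C the aldehyde reacts far faster than the acetate.

**Step 7**
Reactants: 13 (3S,4R,6E,9S,10E)-4-chloro-3-hydroxy-13,13-dimethoxy-2,6,10-trimethyltrideca-1,6,10-trien-9-yl acetate
Product: 14 (3R,4R,6E,9S,10E)-3,4-dichloro-13,13-dimethoxy-2,6,10-trimethyltrideca-1,6,10-trien-9-yl acetate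
Conditions: PPh3, hexachloroacetone, CH2Cl2, 0 °C → rt
Reagents that add atoms: hexachloroacetone, O=C(C(Cl)(Cl)Cl)C(Cl)(Cl)Cl
Why: Appel-type deoxychlorination with PPh3/hexachloroacetone converts secondary allylic alcohols into chlorides by SN2 with inversion and little allylic transposition, which turns the anti chlorohydrin into the syn dichloride that carries C2 and C3 of the target.

**Step 8**
Reactants: 14 (3R,4R,6E,9S,10E)-3,4-dichloro-13,13-dimethoxy-2,6,10-trimethyltrideca-1,6,10-trien-9-yl acetate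
Product: 15 (2S,4R,4aR,6R,7R,8aR)-6,7-dichloro-4-(2,2-dimethoxyethyl)-4a,8,8-trimethyl-3-methylidenedecahydronaphthalen-2-yl acetate (labdane positions: 2α,3β-dichloro, 7β-acetoxy, 8(17)-ene, trans-decalin)
Conditions: Co(salen)Cl catalyst C36H52ClCoN2O2 [salen = N,N'-bis(3,5-di-tert-butylsalicylidene)-1,2-cyclohexanediaminate] (5 mol %), PhSiH3 (10 mol %), PhH (0.02 M), 22 °C, Ar
Reagents that add atoms: none
Why: Proposed new method: a trivalent cobalt hydride formed from Co(salen)Cl and catalytic PhSiH3 transfers a hydrogen atom to the 1,1-disubstituted alkene (the trisubstituted alkenes react far more slowly), the tertiary C4 radical closes 6-endo on C5 faster than it can lose the β-chlorine (C–Cl β-scission is about 20 kcal/mol uphill), the C10 radical closes 6-endo on C9, and divalent cobalt takes a hydrogen atom from the unhindered C17 methyl of the tertiary C8 radical, which releases the exocyclic alkene and regenerates the hydride; a chair–chair transition state with both chlorines and the acetate equatorial and two E alkenes gives the trans-decalin with H5 α, CH3-10 β and the C9 chain equatorial; the closest known reactions are cobalt–salen hydride cycloisomerisations of dienes and HAT-initiated radical polyene bicyclisations.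

**Step 9**
Reactants: 15 (2S,4R,4aR,6R,7R,8aR)-6,7-dichloro-4-(2,2-dimethoxyethyl)-4a,8,8-trimethyl-3-methylidenedecahydronaphthalen-2-yl acetate
Product: 16 (2S,4R,4aR,6R,7R,8aR)-6,7-dichloro-4a,8,8-trimethyl-3-methylidene-4-(2-oxoethyl)decahydronaphthalen-2-yl acetate
Conditions: 1 M aq HCl, THF, 0 °C → rt
Reagents that add atoms: water, O
Why: Acid-catalysed acetal hydrolysis is much faster than any reaction of the secondary acetate, the chlorides or the 1,1-disubstituted alkene, and no stereocentre is touched.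

**Step 10**
Reactants: 17 3-cyanopropanoic acid
Product: 19 (R)-4-(4-benzyl-2-oxo-1,3-oxazolidin-3-yl)-4-oxobutanenitrile, via mixed pivalic anhydride 18 (not isolated)
Conditions: PivCl, Et3N, THF, −20 °C; then (R)-4-benzyl-2-oxazolidinone, LiCl, rt
Reagents that add atoms: (R)-4-benzyl-2-oxazolidinone, O=C1N[C@H](Cc2ccccc2)CO1
Why: Mixed-anhydride N-acylation of the oxazolidinone occurs at the unhindered cyanopropanoyl carbonyl of the pivalic anhydride.

**Step 11**
Reactants: 16 (2S,4R,4aR,6R,7R,8aR)-6,7-dichloro-4a,8,8-trimethyl-3-methylidene-4-(2-oxoethyl)decahydronaphthalen-2-yl acetate; 19 (R)-4-(4-benzyl-2-oxo-1,3-oxazolidin-3-yl)-4-oxobutanenitrile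
Product: 20 (2S,4R,4aR,6R,7R,8aR)-4-[(2S,3R)-4-[(4R)-4-benzyl-2-oxo-1,3-oxazolidin-3-yl]-3-(cyanomethyl)-2-hydroxy-4-oxobutyl]-6,7-dichloro-4a,8,8-trimethyl-3-methylidenedecahydronaphthalen-2-yl acetate
Conditions: 19, Bu2BOTf, iPr2NEt, CH2Cl2, −78 → 0 °C; then 16, −78 → 0 °C; then pH 7 buffer, MeOH, 30% H2O2, 0 °C
Reagents that add atoms: none
Why: Evans syn-aldol reaction, in which the Z boron enolate (soft enolisation occurs at the imide α-carbon, not next to the nitrile) reacts through a Zimmerman–Traxler chair whose face is fixed by the (R)-benzyl auxiliary, setting C12 (S) and C13 (R).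

**Step 12**
Reactants: 20 (2S,4R,4aR,6R,7R,8aR)-4-[(2S,3R)-4-[(4R)-4-benzyl-2-oxo-1,3-oxazolidin-3-yl]-3-(cyanomethyl)-2-hydroxy-4-oxobutyl]-6,7-dichloro-4a,8,8-trimethyl-3-methylidenedecahydronaphthalen-2-yl acetate
Product: 22 haterumaimide A, via primary amide 21 (not isolated)
Conditions: [PtH(PMe2OH)(PMe2O)2H] (5 mol %), EtOH/H2O (4:1), 60 °C; then Et3N, DMAP (10 mol %), CH2Cl2, rt
Reagents that add atoms: water, O
Why: Neutral platinum-catalysed nitrile hydration gives the primary amide, whose nitrogen then acylates intramolecularly (5-exo) on the activated acyl oxazolidinone to close the succinimide and expel the auxiliary, with no external nucleophile to attack the C7 acetate and no base strong enough for retro-aldol cleavage.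

**Compound list**
1 | methacrolein | C=C(C)C=O | starting material
2 | 4,4-dimethoxybut-1-ene | C=CCC(OC)OC | starting material
3 | (E)-5,5-dimethoxy-2-methylpent-2-enal | COC(OC)C/C=C(C)/C=O | intermediate
4 | 3-methylbut-3-en-2-one | CC(=O)C(C)=C | starting material
5 | (5S,6E)-5-hydroxy-9,9-dimethoxy-2,6-dimethylnona-1,6-dien-3-one | COC(OC)C/C=C(C)/[C@@H](O)CC(=O)C(C)=C | intermediate
6 | acetaldehyde | CC=O | starting material
7 | (3S,5S,6E)-3-hydroxy-9,9-dimethoxy-2,6-dimethylnona-1,6-dien-5-yl acetate | COC(OC)C/C=C(C)/[C@@H](OC(C)=O)C[C@H](O)C(C)=C | intermediate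
8 | ethyl vinyl ether | C=COCC | starting material
9 | (3S,5S,6E)-3-(ethenyloxy)-9,9-dimethoxy-2,6-dimethylnona-1,6-dien-5-yl acetate | COC(OC)C/C=C(C)/[C@@H](OC(C)=O)C[C@H](OC=C)C(C)=C | intermediate (not isolated)
10 | (4E,7S,8E)-11,11-dimethoxy-4,8-dimethyl-1-oxoundeca-4,8-dien-7-yl acetate | COC(OC)C/C=C(C)/[C@@H](OC(C)=O)C/C=C(C)/CCC=O | intermediate
11 | (2R,4E,7S,8E)-2-chloro-11,11-dimethoxy-4,8-dimethyl-1-oxoundeca-4,8-dien-7-yl acetate | COC(OC)C/C=C(C)/[C@@H](OC(C)=O)C/C=C(C)/C[C@@H](Cl)C=O | intermediate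
12 | isopropenylmagnesium bromide | C=C(C)[Mg]Br | starting material
13 | (3S,4R,6E,9S,10E)-4-chloro-3-hydroxy-13,13-dimethoxy-2,6,10-trimethyltrideca-1,6,10-trien-9-yl acetate | COC(OC)C/C=C(C)/[C@@H](OC(C)=O)C/C=C(C)/C[C@@H](Cl)[C@@H](O)C(C)=C | intermediate
14 | (3R,4R,6E,9S,10E)-3,4-dichloro-13,13-dimethoxy-2,6,10-trimethyltrideca-1,6,10-trien-9-yl acetate | COC(OC)C/C=C(C)/[C@@H](OC(C)=O)C/C=C(C)/C[C@@H](Cl)[C@H](Cl)C(C)=C | intermediate
15 | (2S,4R,4aR,6R,7R,8aR)-6,7-dichloro-4-(2,2-dimethoxyethyl)-4a,8,8-trimethyl-3-methylidenedecahydronaphthalen-2-yl acetate | C=C1[C@@H](OC(C)=O)C[C@H]2C(C)(C)[C@@H](Cl)[C@H](Cl)C[C@]2(C)[C@H]1CC(OC)OC | intermediate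
16 | (2S,4R,4aR,6R,7R,8aR)-6,7-dichloro-4a,8,8-trimethyl-3-methylidene-4-(2-oxoethyl)decahydronaphthalen-2-yl acetate | C=C1[C@@H](OC(C)=O)C[C@H]2C(C)(C)[C@@H](Cl)[C@H](Cl)C[C@]2(C)[C@H]1CC=O | intermediate
17 | 3-cyanopropanoic acid | N#CCCC(=O)O | starting material
18 | 3-cyanopropanoic pivalic anhydride | N#CCCC(=O)OC(=O)C(C)(C)C | intermediate (not isolated)
19 | (R)-4-(4-benzyl-2-oxo-1,3-oxazolidin-3-yl)-4-oxobutanenitrile | N#CCCC(=O)N1[C@H](Cc2ccccc2)COC1=O | intermediate
20 | Evans syn-aldol adduct, (2S,3R)-cyanomethyl hydroxy imide on the decalin of 16 (full name in step 11) | C=C1[C@@H](OC(C)=O)C[C@H]2C(C)(C)[C@@H](Cl)[C@H](Cl)C[C@]2(C)[C@H]1C[C@H](O)[C@@H](CC#N)C(=O)N1[C@H](Cc2ccccc2)COC1=O | intermediate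
21 | primary amide of 20 (cyanomethyl replaced by 2-amino-2-oxoethyl, same configuration) | C=C1[C@@H](OC(C)=O)C[C@H]2C(C)(C)[C@@H](Cl)[C@H](Cl)C[C@]2(C)[C@H]1C[C@H](O)[C@@H](CC(N)=O)C(=O)N1[C@H](Cc2ccccc2)COC1=O | intermediate (not isolated)
22 | haterumaimide A, (3R)-3-[(1S)-2-[(1R,3S,4aR,6R,7R,8aR)-3-acetoxy-6,7-dichloro-5,5,8a-trimethyl-2-methylidenedecahydronaphthalen-1-yl]-1-hydroxyethyl]pyrrolidine-2,5-dione | C=C1[C@@H](OC(C)=O)C[C@H]2C(C)(C)[C@@H](Cl)[C@H](Cl)C[C@]2(C)[C@H]1C[C@H](O)[C@H]1CC(=O)NC1=O | target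

**Step count and risks**
Total steps: 12. Longest linear sequence: 11 (steps 1–9, 11, 12); step 10 is a one-step side branch.

Most likely to fail, step 8. The cobalt hydride may only isomerise the isopropenyl group, the β-chloro radical may lose chlorine, or the last hydrogen abstraction may give endocyclic alkenes. The fallback sets out from 14 and changes the terminating group from an unactivated alkene to an enone. The acetate of 14 is removed (K2CO3, MeOH, 0 °C) to give the trienol F1, and MnO2 in CH2Cl2 oxidises it to the trienone F2. Under the same cobalt hydride initiation, ring B now closes by a polarity-matched 6-endo radical conjugate addition at C9, and the C8 α-keto radical gives up a C17 hydrogen to divalent cobalt to form the bicyclic exocyclic enone F3. Luche reduction (NaBH4, CeCl3·7H2O, MeOH, −78 °C, axial hydride) gives the 7β-allylic alcohol F4, and Ac2O/DMAP/pyridine returns to the route at 15.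

Second, step 7. The alcohol is allylic, carries a 2-methyl group open to SN2' attack, and has a neighbouring chlorine that slows SN2 and can participate. The fallback sets out from 13 and avoids an activated allylic alcohol. NaH in THF at 0 °C closes the chlorohydrin to the trans-vinyl epoxide F5 with inversion at C2. Ph3PCl2 in CH2Cl2 then opens the epoxide twice with inversion, first at the allylic C3 and then at C2. The net result is retention at C2 and inversion at C3, which is the same dichloride 14, where the route is rejoined.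

Third, step 12. Hydration may stall, or the C12 hydroxyl may add to the platinum-activated nitrile. The fallback sets out from 16 and brings the nitrogen in as ammonia instead of as a nitrile. Succinyl chloride and two equivalents of lithiated (R)-4-benzyl-2-oxazolidinone give the symmetric bis-imide F6. Its mono boron enolate (Bu2BOTf 1.1 equiv, iPr2NEt, CH2Cl2, −78 °C) adds to 16 with the same Evans syn selectivity to give the bis-imide aldol adduct F7. NH3 (1.1 equiv, THF, −20 °C) cleaves the unhindered acyl oxazolidinone, and the amide formed closes on the second one to give the succinimide, so the route is rejoined at 22; these conditions leave the C7 acetate alone.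

**Further compounds**
F1 | step 8 | (3R,4R,6E,9S,10E)-3,4-dichloro-13,13-dimethoxy-2,6,10-trimethyltrideca-1,6,10-trien-9-ol | COC(OC)C/C=C(C)/[C@@H](O)C/C=C(C)/C[C@@H](Cl)[C@H](Cl)C(C)=C
F2 | step 8 | (3R,4R,6E,10E)-3,4-dichloro-13,13-dimethoxy-2,6,10-trimethyltrideca-1,6,10-trien-9-one | COC(OC)C/C=C(C)/C(=O)C/C=C(C)/C[C@@H](Cl)[C@H](Cl)C(C)=C
F3 | step 8 | (4R,4aR,6R,7R,8aR)-6,7-dichloro-4-(2,2-dimethoxyethyl)-4a,8,8-trimethyl-3-methylideneoctahydronaphthalen-2(1H)-one | C=C1C(=O)C[C@H]2C(C)(C)[C@@H](Cl)[C@H](Cl)C[C@]2(C)[C@H]1CC(OC)OC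
F4 | step 8 | (2S,4R,4aR,6R,7R,8aR)-6,7-dichloro-4-(2,2-dimethoxyethyl)-4a,8,8-trimethyl-3-methylidenedecahydronaphthalen-2-ol | C=C1[C@@H](O)C[C@H]2C(C)(C)[C@@H](Cl)[C@H](Cl)C[C@]2(C)[C@H]1CC(OC)OC
F5 | step 7 | (3S,4S,6E,9S,10E)-3,4-epoxy-13,13-dimethoxy-2,6,10-trimethyltrideca-1,6,10-trien-9-yl acetate | COC(OC)C/C=C(C)/[C@@H](OC(C)=O)C/C=C(C)/C[C@@H]1O[C@H]1C(C)=C
F6 | step 12 | 1,4-bis[(4R)-4-benzyl-2-oxo-1,3-oxazolidin-3-yl]butane-1,4-dione | O=C(CCC(=O)N1[C@H](Cc2ccccc2)COC1=O)N1[C@H](Cc2ccccc2)COC1=O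
F7 | step 12 | bis-imide syn-aldol adduct of 16 (C12 S, C13 R; both carbonyls of the succinyl unit carry the (R)-4-benzyl-2-oxazolidinone) | C=C1[C@@H](OC(C)=O)C[C@H]2C(C)(C)[C@@H](Cl)[C@H](Cl)C[C@]2(C)[C@H]1C[C@H](O)[C@@H](CC(=O)N1[C@H](Cc2ccccc2)COC1=O)C(=O)N1[C@H](Cc2ccccc2)COC1=O
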